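The 5-7 skeleton is traced back to a 6-6 decalin made from (S)-Wieland–Miescher ketone. In the key step BF3 opens the allylic C–O bond of a cis-fused vinyl epoxide and the methyl-bearing quaternary fusion carbon (C10) shifts from the oxygenated fusion carbon (C5) to its neighbour (C6): six-membered ring B contracts to the cyclopentane while ring A expands to the cycloheptanone. The step exploits the array C5(O)–C6(H)–C10(quaternary) of the target: C5 becomes the ketone that later carries the 4-hydroxybenzoate, C6 the trans ring-fusion CH. The C7=C8 alkene that assists ionisation is afterwards converted into the isopropyl carbinol, and ring A is completed last.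

Key step: step 6

Remark: C1–C10 label the ten ring carbons as in the decalin (C10 methyl-bearing fusion carbon, C1–C4 rest of ring A, C5 second fusion carbon, C6–C9 rest of ring B) and keep these labels after the rearrangement; β is the face of the C10 methyl, α the opposite face.

Step 1
Reactants: 1 (S)-Wieland–Miescher ketone
Product: 2 (4aS,5S)-5-hydroxy-4a-methyl-4,4a,5,6,7,8-hexahydronaphthalen-2(3H)-one (C1 hydroxyl β)
Conditions: NaBH4 (0.3 equiv), EtOH, −10 °C
Reagents that add atoms: none
Why: Borohydride reduces the saturated C1 ketone faster than the enone (chemoselective 1,2-reduction), and axial hydride delivery anti to the angular methyl should set the C1 hydroxyl β, cis to the methyl.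

Step 2
Reactants: 2 hydroxy enone
Product: 3 1β-benzyloxy enone
Conditions: benzyl 2,2,2-trichloroacetimidate, TfOH (cat.), CH2Cl2/cyclohexane, 0 °C to rt
Reagents that add atoms: benzyl 2,2,2-trichloroacetimidate, N=C(OCc1ccccc1)C(Cl)(Cl)Cl
Why: Acid-catalysed imidate O-benzylation protects the neopentylic alcohol without base, so the enone is not enolised, and the equatorial 1β-benzyloxy group later biases the decalin conformation for the key step.

Step 3
Reactants: 3 1β-benzyloxy enone
Product: 4 cis-fused 1β-benzyloxy-5β,6β-epoxy-10-methyldecalin-7-one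
Conditions: 30% H2O2, NaOH, MeOH, 0 °C
Reagents that add atoms: hydrogen peroxide, OO
Why: Weitz–Scheffer nucleophilic epoxidation of the enone, in which hydroperoxide adds axially to C5 on the face of the angular methyl (as steroidal 4-en-3-ones give 4β,5β-epoxides), should set C5 and C6 as the 5β,6β-epoxide.

Step 4
Reactants: 4 epoxy ketone
Product: 6 C7=C8 enol triflate of the epoxy ketone, via potassium enolate 5 (not isolated)
Conditions: KN(SiMe3)2, THF, −78 °C; then PhNTf2
Reagents that add atoms: N-phenylbis(trifluoromethanesulfonimide), O=S(=O)(N(c1ccccc1)S(=O)(=O)C(F)(F)F)C(F)(F)F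
Why: Kinetic deprotonation at C8, the only position that gives a strain-free enolate, followed by O-sulfonylation gives the enol triflate.

Step 5
Reactants: 6 enol triflate
Product: 7 1β-benzyloxy-5β,6β-epoxy-7-isopropyl-10-methyloctal-7-ene (vinyl epoxide)
Conditions: iPrMgCl (1.2 equiv), Fe(acac)3 (5 mol %), THF/NMP, −30 °C
Reagents that add atoms: isopropylmagnesium chloride, CC(C)[Mg]Cl
Why: Iron-catalysed Kumada-type sp2–sp3 coupling of alkenyl triflates with secondary alkyl Grignard reagents is fast at low temperature and should outrun attack on the epoxide.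

Step 6
Reactants: 7 vinyl epoxide
Product: 8 trans-fused 1β-benzyloxy-7-isopropyl-10-methylbicyclo[5.3.0]dec-7-en-5-one (H-6 α)
Conditions: BF3·OEt2 (1.2 equiv), CH2Cl2, −78 °C; cold pH 7 buffer quench
Reagents that add atoms: none
Why: BF3 coordinates the epoxide oxygen and the allylic C6–O bond ionises with assistance of the C7=C8 alkene, while the C5–C10 bond, lying on the face opposite the departing oxygen in the favoured cis-decalin conformer (1β-benzyloxy equatorial, C5–O axial on ring B), shifts to C6 and the C5–O–BF3 alkoxide collapses to the ketone. The closest known reaction types are the Lewis acid-promoted Meinwald (semipinacol) rearrangement of vinyl epoxides and the pinacol-type ring contraction of decalin 5-hydroxy 6-sulfonates to hydroazulenones. The cyclopentane closes by a suprafacial 1,2-alkyl shift (C10–C6 forms as C10–C5 breaks, a ring contraction and not an exo or endo cyclisation), and the same shift enlarges ring A to the seven-membered ketone. The new stereocentre C6 is formed with inversion, anti to the β epoxide C–O bond set in step 3, which gives the trans ring fusion (H-6 α), and C10 migrates with retention. The step needs C6–O rather than C5–O cleavage, secured by the allylic position of C6, and migration of C10 rather than of the ring A methylene C4, secured by the higher migratory aptitude of the tertiary carbon and by the conformer in which C4 is equatorial to ring B. Low temperature and a buffered quench should prevent enolisation of the doubly activated C6–H.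

Step 7
Reactants: 8 hydroazulenone
Product: 9 7α,8α-epoxide of 8
Conditions: mCPBA, NaHCO3, CH2Cl2, 0 °C
Reagents that add atoms: 3-chloroperoxybenzoic acid, OOC(=O)c1cccc(Cl)c1
Why: Prilezhaev epoxidation of the only alkene, from the α face of the cyclopentene (anti to the C10 methyl and to the C5 branch on C6), should set the C7–O bond α.

Step 8
Reactants: 9 epoxy ketone
Product: 10 1β-benzyloxy-7β-isopropyl-10-methylbicyclo[5.3.0]decane-5β,7α-diol (H-6 α)
Conditions: LiAlH4, THF, −20 °C, then reflux
Reagents that add atoms: none
Why: Hydride should reduce the C5 ketone from the less hindered α face (β face shielded by the C10 methyl and the C7 isopropyl) to the 5β-alcohol and open the trisubstituted epoxide by SN2 attack at the less substituted C8, leaving the tertiary 7α-alcohol.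

Step 9
Reactants: 10 diol; 11 4-[(tert-butyldimethylsilyl)oxy]benzoic acid
Product: 12 C5 4-(tert-butyldimethylsilyloxy)benzoate of 10
Conditions: DCC, DMAP, CH2Cl2, rt to 40 °C
Reagents that add atoms: 11 4-[(tert-butyldimethylsilyl)oxy]benzoic acid, CC(C)(C)[Si](C)(C)Oc1ccc(cc1)C(O)=O
Why: Steglich esterification acylates the secondary C5 hydroxyl, while the tertiary C7 hydroxyl does not react.

Step 10
Reactants: 12 benzyl ether ester
Product: 13 1β-alcohol
Conditions: H2 (1 atm), Pd/C, EtOAc, rt
Reagents that add atoms: none
Why: Hydrogenolysis of the benzyl ether over palladium is clean because no alkene is present at this stage and the aryl silyl ether and the benzoate are inert.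

Step 11
Reactants: 13 1β-alcohol
Product: 15 C1-keto C2=C3 enone, via C1 ketone 14 (not isolated)
Conditions: IBX (3 equiv), DMSO/fluorobenzene, rt, then 70 °C
Reagents that add atoms: none
Why: 2-Iodoxybenzoic acid first oxidises the secondary alcohol and then, at higher temperature, dehydrogenates the ketone through its only enolisable position C2 (IBX dehydrogenation).

Step 12
Reactants: 15 enone
Product: 17 3-methyl C2=C3 enone, via lithium enolate 16 (not isolated)
Conditions: Me2CuLi (3 equiv), THF, −78 °C; then PhS(Cl)=N-tBu, −78 °C to rt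
Reagents that add atoms: lithium dimethylcuprate, [Li+].C[Cu-]C
Why: Cuprate conjugate addition installs the C3 methyl and the enolate is dehydrogenated in the same flask by the sulfinimidoyl chloride (Mukaiyama dehydrogenation), which restores the C2=C3 alkene and removes the transient C3 stereocentre; one equivalent of cuprate is consumed by the tertiary hydroxyl.

Step 13
Reactants: 17 3-methyl enone
Product: 18 1β-allylic alcohol
Conditions: NaBH4, CeCl3·7H2O, MeOH, −78 °C
Reagents that add atoms: none
Why: Luche 1,2-reduction, with hydride adding anti to the axial C10 methyl, should give the 1β-alcohol.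

Step 14
Reactants: 18 1β-allylic alcohol; 19 3-methylbutanoic acid
Product: 20 silyl-protected target (1α-isovalerate)
Conditions: PPh3, DIAD, toluene, 0 °C to rt
Reagents that add atoms: 19 3-methylbutanoic acid, CC(C)CC(O)=O
Why: Mitsunobu esterification displaces the alkoxyphosphonium ion by isovalerate in an SN2 reaction with inversion, setting the 1α configuration; the tertiary alcohol is inert.

Step 15
Reactants: 20 silyl-protected target
Product: 21 target CNP0086724.4
Conditions: Bu4NF, AcOH, THF, 0 °C
Reagents that add atoms: none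
Why: Fluoride cleaves the aryl silyl ether much faster than either ester is attacked, and acetic acid buffering suppresses acyl transfer.

Compound list
1 | (S)-Wieland–Miescher ketone, (8aS)-8a-methyl-3,4,8,8a-tetrahydronaphthalene-1,6(2H,7H)-dione | C[C@]12CCC(=O)C=C1CCCC2=O | starting material
2 | (4aS,5S)-5-hydroxy-4a-methyl-4,4a,5,6,7,8-hexahydronaphthalen-2(3H)-one (1β-OH) | C[C@]12CCC(=O)C=C1CCC[C@@H]2O | intermediate
3 | 1β-benzyloxy enone (benzyl ether of 2) | C[C@]12CCC(=O)C=C1CCC[C@@H]2OCc1ccccc1 | intermediate
4 | cis-fused 1β-benzyloxy-5β,6β-epoxy-10-methyldecalin-7-one | C[C@]12CCC(=O)[C@@H]3O[C@@]31CCC[C@@H]2OCc1ccccc1 | intermediate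
5 | potassium C7(C8)-enolate of 4 | C[C@]12CC=C([O-])[C@@H]3O[C@@]31CCC[C@@H]2OCc1ccccc1.[K+] | intermediate (not isolated)
6 | 1β-benzyloxy-5β,6β-epoxy-10-methyloctal-7-en-7-yl trifluoromethanesulfonate | C[C@]12CC=C(OS(=O)(=O)C(F)(F)F)[C@@H]3O[C@@]31CCC[C@@H]2OCc1ccccc1 | intermediate
7 | 1β-benzyloxy-5β,6β-epoxy-7-isopropyl-10-methyloctal-7-ene | C[C@]12CC=C(C(C)C)[C@@H]3O[C@@]31CCC[C@@H]2OCc1ccccc1 | intermediate
8 | trans-fused 1β-benzyloxy-7-isopropyl-10-methylbicyclo[5.3.0]dec-7-en-5-one, H-6 α | C[C@]12CC=C(C(C)C)[C@@H]1C(=O)CCC[C@@H]2OCc1ccccc1 | intermediate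
9 | 7α,8α-epoxide of 8 | C[C@]12C[C@H]3O[C@@]3(C(C)C)[C@@H]1C(=O)CCC[C@@H]2OCc1ccccc1 | intermediate
10 | 1β-benzyloxy-7β-isopropyl-10-methylbicyclo[5.3.0]decane-5β,7α-diol, H-6 α | C[C@]12CC[C@](O)(C(C)C)[C@@H]1[C@H](O)CCC[C@@H]2OCc1ccccc1 | intermediate
11 | 4-[(tert-butyldimethylsilyl)oxy]benzoic acid | CC(C)(C)[Si](C)(C)Oc1ccc(cc1)C(O)=O | starting material
12 | C5β 4-(tert-butyldimethylsilyloxy)benzoate of 10 | C[C@]12CC[C@](O)(C(C)C)[C@@H]1[C@H](OC(=O)c3ccc(O[Si](C)(C)C(C)(C)C)cc3)CCC[C@@H]2OCc4ccccc4 | intermediate
13 | debenzylated 1β-alcohol | C[C@]12CC[C@](O)(C(C)C)[C@@H]1[C@H](OC(=O)c3ccc(O[Si](C)(C)C(C)(C)C)cc3)CCC[C@@H]2O | intermediate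
14 | C1 ketone | C[C@]12CC[C@](O)(C(C)C)[C@@H]1[C@H](OC(=O)c3ccc(O[Si](C)(C)C(C)(C)C)cc3)CCCC2=O | intermediate (not isolated)
15 | C1-keto C2=C3 enone | C[C@]12CC[C@](O)(C(C)C)[C@@H]1[C@H](OC(=O)c3ccc(O[Si](C)(C)C(C)(C)C)cc3)CC=CC2=O | intermediate
16 | lithium C1(C2)-enolate of the 3-methyl ketone (C3 epimers, tertiary hydroxyl drawn free) | C[C@]12CC[C@](O)(C(C)C)[C@@H]1[C@H](OC(=O)c3ccc(O[Si](C)(C)C(C)(C)C)cc3)CC(C)C=C2O[Li] | intermediate (not isolated)
17 | 3-methyl C2=C3 enone | C[C@]12CC[C@](O)(C(C)C)[C@@H]1[C@H](OC(=O)c3ccc(O[Si](C)(C)C(C)(C)C)cc3)CC(C)=CC2=O | intermediate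
18 | 1β-allylic alcohol | C[C@]12CC[C@](O)(C(C)C)[C@@H]1[C@H](OC(=O)c3ccc(O[Si](C)(C)C(C)(C)C)cc3)CC(C)=C[C@@H]2O | intermediate
19 | 3-methylbutanoic acid (isovaleric acid) | CC(C)CC(O)=O | starting material
20 | tert-butyldimethylsilyl ether of the target (1α-isovalerate, 5β-aroyl ester) | CC1=C[C@@H](OC(=O)CC(C)C)[C@@]2(C)CC[C@](O)(C(C)C)[C@@H]2[C@H](OC(=O)c2ccc(O[Si](C)(C)C(C)(C)C)cc2)C1 | intermediate
21 | CNP0086724.4 | CC1=C[C@@H](OC(=O)CC(C)C)[C@@]2(C)CC[C@](O)(C(C)C)[C@@H]2[C@H](OC(=O)c2ccc(O)cc2)C1 | target

Total step count: 15. Longest linear sequence: 15 steps (1 to 21).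

Steps most likely to fail

Step 6. The ring A methylene C4 may migrate instead of C10, the allyl cation may lose a proton to a dienol, or the doubly activated C6–H of the product may epimerise or move the alkene into conjugation. The fallback sets out from 7 and comes back to the route at 10. Vinyl epoxide 7 is heated with LiBr and HMPA in toluene. Bromide opens the allylic C6–O bond with inversion. In the lithium bromohydrin salt only the C5–C10 bond can lie antiperiplanar to the equatorial C6–Br bond, so an SN2-type 1,2-shift should give the cis-fused C6 epimer of 8 F1. DBU then moves the alkene into conjugation to give the C6=C7 enone F2. Weitz–Scheffer epoxidation with tBuOOH and DBU from the α face should give the 6α,7α-epoxy ketone F3. SmI2 with MeOH at −90 °C cleaves the C6–O bond, and kinetic protonation of the samarium enolate from the α face should give the 7α-hydroxy ketone F4 with H-6 α. Anti-selective Evans–Saksena reduction with Me4NBH(OAc)3 delivers hydride from the α face and gives diol 10.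

Step 14. SN2 displacement at the neopentylic allylic carbinol may be outrun by elimination to a diene or by ionisation and SN2′ attack, with loss of inversion. The fallback sets out from 17 and comes back at 20. Enone 17 is reduced under reagent control by Corey–Bakshi–Shibata reduction with (S)-2-methyl-CBS-oxazaborolidine and catecholborane, the quaternary C10 acting as the large group. This should override the substrate bias and give the 1α-allylic alcohol F5, which is acylated with isovaleryl chloride, Et3N and DMAP to give 20.

Step 5. The Grignard reagent may open the epoxide or add in SN2′ fashion to the vinyl epoxide as it forms. The fallback sets out from 6 and comes back at 7. Suzuki–Miyaura coupling of 6 with isopropenylboronic acid pinacol ester (Pd(dppf)Cl2, K3PO4, THF/H2O) gives the isopropenyl diene epoxide F6. Diimide, generated from 2-nitrobenzenesulfonylhydrazide and Et3N, then reduces the less substituted 1,1-disubstituted alkene to give 7.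

Further compounds
F1 | step 6 | cis-fused C6 epimer of 8 (H-6 β) | C[C@]12CC=C(C(C)C)[C@H]1C(=O)CCC[C@@H]2OCc1ccccc1
F2 | step 6 | C6=C7 conjugated enone | C[C@]12CCC(C(C)C)=C1C(=O)CCC[C@@H]2OCc1ccccc1
F3 | step 6 | 6α,7α-epoxy-5-ketone | C[C@]12CC[C@@]3(C(C)C)O[C@]31C(=O)CCC[C@@H]2OCc1ccccc1
F4 | step 6 | 7α-hydroxy-5-ketone with H-6 α | C[C@]12CC[C@](O)(C(C)C)[C@@H]1C(=O)CCC[C@@H]2OCc1ccccc1
F5 | step 14 | 1α-allylic alcohol (C1 epimer of 18) | C[C@]12CC[C@](O)(C(C)C)[C@@H]1[C@H](OC(=O)c3ccc(O[Si](C)(C)C(C)(C)C)cc3)CC(C)=C[C@H]2O
F6 | step 5 | 1β-benzyloxy-5β,6β-epoxy-7-isopropenyl-10-methyloctal-7-ene | C[C@]12CC=C(C(C)=C)[C@@H]3O[C@@]31CCC[C@@H]2OCc1ccccc1
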